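## Retrosynthetic overview

1. Feature: number each quinone ring C1(=O), C2(OH), C3(CH3), C4(=O), C5 (ring-to-ring bond), C6 (side chain), with primes for ring B. Rings A and B differ only in the primary 2-arylethyl group on C6/C6'. Without these chains the core is a twofold-symmetric 5,5'-biquinone whose only ring C–H bonds are C6–H and C6'–H.
2. The C2 and C2' hydroxyls are unmasked last from methoxyquinones (vinylogous esters), which leaves the anisole ether untouched.
3. Key disconnection: C6'–CH2 (step 6) and C6–CH2 (step 7, the same reaction run again) are cut. This gives the symmetrical bis(methoxyquinone) and the 2-arylethyl radicals released by decarboxylation of 3-phenylpropanoic and 3-(2-methoxyphenyl)propanoic acid.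
4. The core comes from C5–C5' oxidative homocoupling of 1,2,4-trimethoxy-3-methylbenzene followed by oxidative demethylation. The monomer comes from 2,6-dimethoxytoluene by formylation, Dakin oxidation and O-methylation.
5. No ring is built: rings A and B are the benzene ring of 2,6-dimethoxytoluene, and both phenyl rings arrive with the acids.

Key step: step 6

Assumption: the C5–C5' bond carries four ortho substituents and may be a stereogenic axis, but the target SMILES has no axial descriptor, so 12 and 14 are taken as racemic (or freely rotating) and no axial control is attempted.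

## Route

Step 1
Reactants: 1 2,6-dimethoxytoluene
Product: 3 2,4-dimethoxy-3-methylbenzaldehyde, via aryl iminium salt 2 (not isolated)
Conditions: POCl3, DMF, 0 to 80 °C; then H2O
Reagents that add atoms: N,N-dimethylformamide CN(C)C=O; water O
Why: Vilsmeier–Haack formylation: the chloroiminium ion made from DMF and POCl3 attacks the ring carbon that is para to one methoxy group and ortho to the other (the two such positions are equivalent by symmetry), and water then hydrolyses iminium salt 2 to the aldehyde.

Step 2
Reactants: 3 2,4-dimethoxy-3-methylbenzaldehyde
Product: 5 2,4-dimethoxy-3-methylphenol, via aryl formate 4 (not isolated)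
Conditions: 30% aq H2O2, cat. H2SO4, MeOH, rt
Reagents that add atoms: hydrogen peroxide OO
Why: Acid-catalysed Dakin oxidation (a Baeyer–Villiger-type 1,2-shift): the electron-rich aryl group migrates from carbon to oxygen in the hydroperoxide adduct of the aldehyde, and methanol cleaves formate 4 in the same flask.

Step 3
Reactants: 5 2,4-dimethoxy-3-methylphenol
Product: 6 1,2,4-trimethoxy-3-methylbenzene
Conditions: MeI, K2CO3, acetone, reflux
Reagents that add atoms: iodomethane CI
Why: Williamson ether synthesis on the phenoxide, which removes the free phenol that would otherwise steer the next oxidation to coupling ortho to the hydroxyl group (C6) and leaves C5 as the most activated ring position.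

Step 4
Reactants: 6 1,2,4-trimethoxy-3-methylbenzene (two molecules)
Product: 7 2,2',4,4',5,5'-hexamethoxy-3,3'-dimethylbiphenyl (the C5–C5' linked dimer of 6)
Conditions: PhI(OCOCF3)2 (0.55 equiv), BF3·OEt2, CH2Cl2, −78 to −40 °C
Reagents that add atoms: none
Why: Hypervalent-iodine oxidative biaryl coupling of a phenol ether through its radical cation: bond formation is expected at C5, para to the C2 methoxy and ortho to the C4 methoxy group, the same carbon at which this arene is known to be formylated and brominated, and because both partners are the same molecule there is no cross-coupling selectivity to control.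

Step 5
Reactants: 7 2,2',4,4',5,5'-hexamethoxy-3,3'-dimethylbiphenyl
Product: 8 2,2'-dimethoxy-3,3'-dimethyl-5,5'-bi(1,4-benzoquinone) (C6–H and C6'–H free)
Conditions: (NH4)2Ce(NO3)6 (4.5 equiv), MeCN/H2O, 0 °C
Reagents that add atoms: water O
Why: Oxidative demethylation of para-dimethoxyarenes with tetravalent cerium: in each ring the para-related C1 and C4 methoxy groups are lost as methanol and replaced by carbonyl oxygen from water, whereas the C2 methoxy group stays as the vinylogous ester of the para-quinone.

Step 6
Reactants: 8 2,2'-dimethoxy-3,3'-dimethyl-5,5'-bi(1,4-benzoquinone); 9 3-phenylpropanoic acid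
Product: 10 2,2'-dimethoxy-3,3'-dimethyl-6'-(2-phenylethyl)-5,5'-bi(1,4-benzoquinone)
Conditions: 9 (0.7 equiv), AgNO3 (0.2 equiv), (NH4)2S2O8 (0.8 equiv, slow addition), MeCN/H2O, 65 °C; chromatography, recovered 8 recycled
Reagents that add atoms: none
Why: Persulfate raises monovalent silver to divalent silver, which takes one electron from the carboxylate of 9, and loss of CO2 leaves the primary 2-phenylethyl radical. This nucleophilic radical adds to C6' of the electron-poor quinone, giving an adduct radical delocalised over C5', the C4' carbonyl and the neighbouring ring, and a second one-electron oxidation with loss of the C6' proton restores the quinone. The closest known reaction type is the Minisci-type silver/persulfate decarboxylative C–H alkylation of quinones, which is established for trisubstituted benzoquinones that keep a single ring C–H. No ring is closed and no stereocentre is created. Regioselectivity is fixed by the substrate, since C2', C3' and C5' are substituted and C6' is the only ring carbon that can lose a proton after addition. The selectivity that has to be managed is mono- against double alkylation of two equivalent rings: it is essentially statistical (the first chain should add only a little twist and shielding around C6–H), so 9 and the oxidant are kept below one equivalent, the run is stopped at partial conversion, 10 is separated and unreacted 8 goes back into the step.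

Step 7
Reactants: 10 2,2'-dimethoxy-3,3'-dimethyl-6'-(2-phenylethyl)-5,5'-bi(1,4-benzoquinone); 11 3-(2-methoxyphenyl)propanoic acid
Product: 12 2,2'-dimethoxy-6-[2-(2-methoxyphenyl)ethyl]-3,3'-dimethyl-6'-(2-phenylethyl)-5,5'-bi(1,4-benzoquinone)
Conditions: 11 (2.5 equiv, in portions), AgNO3 (0.3 equiv), (NH4)2S2O8 (2.5 equiv, slow addition), MeCN/H2O, 65 °C
Reagents that add atoms: none
Why: Second run of the Minisci-type silver/persulfate decarboxylative alkylation: C6–H of ring A is the only ring C–H left in 10, so the acid can be used in excess, and the oxidisable anisole ring is brought in last so that it meets the oxidant only once.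

Step 8
Reactants: 12 2,2'-dimethoxy-6-[2-(2-methoxyphenyl)ethyl]-3,3'-dimethyl-6'-(2-phenylethyl)-5,5'-bi(1,4-benzoquinone)
Product: 14 2,2'-dihydroxy-6-[2-(2-methoxyphenyl)ethyl]-3,3'-dimethyl-6'-(2-phenylethyl)-5,5'-bi(1,4-benzoquinone) (target), via disodium bis(quinonolate) 13 (not isolated)
Conditions: 1 M aq NaOH, MeOH, Ar, rt to 40 °C; then 1 M HCl
Reagents that add atoms: sodium hydroxide [Na+].[OH-]
Why: Addition–elimination at a vinylogous ester: hydroxide adds to C2 and C2', the β-carbons of the C4 and C4' enones, methoxide leaves and the stabilised hydroxyquinone anions resist further attack, while the anisole ether has no such activation and is untouched, and acid then liberates the two hydroxyquinones.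

## Compound list

1 | 2,6-dimethoxytoluene | COc1cccc(OC)c1C | starting material
2 | N-(2,4-dimethoxy-3-methylbenzylidene)-N-methylmethanaminium dichlorophosphate | COc1ccc(C=[N+](C)C)c(OC)c1C.[O-]P(=O)(Cl)Cl | intermediate
3 | 2,4-dimethoxy-3-methylbenzaldehyde | COc1ccc(C=O)c(OC)c1C | intermediate
4 | 2,4-dimethoxy-3-methylphenyl formate | COc1ccc(OC=O)c(OC)c1C | intermediate
5 | 2,4-dimethoxy-3-methylphenol | COc1ccc(O)c(OC)c1C | intermediate
6 | 1,2,4-trimethoxy-3-methylbenzene | COc1ccc(OC)c(OC)c1C | intermediate
7 | 2,2',4,4',5,5'-hexamethoxy-3,3'-dimethylbiphenyl | COc1cc(-c2cc(OC)c(OC)c(C)c2OC)c(OC)c(C)c1OC | intermediate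
8 | 2,2'-dimethoxy-3,3'-dimethyl-5,5'-bi(1,4-benzoquinone) | COC1=C(C)C(=O)C(=CC1=O)C1=CC(=O)C(OC)=C(C)C1=O | intermediate
9 | 3-phenylpropanoic acid | OC(=O)CCc1ccccc1 | starting material
10 | 2,2'-dimethoxy-3,3'-dimethyl-6'-(2-phenylethyl)-5,5'-bi(1,4-benzoquinone) | COC1=C(C)C(=O)C(=CC1=O)C1=C(CCc2ccccc2)C(=O)C(OC)=C(C)C1=O | intermediate
11 | 3-(2-methoxyphenyl)propanoic acid | COc1ccccc1CCC(=O)O | starting material
12 | 2,2'-dimethoxy-6-[2-(2-methoxyphenyl)ethyl]-3,3'-dimethyl-6'-(2-phenylethyl)-5,5'-bi(1,4-benzoquinone) | COC1=C(C)C(=O)C(=C(CCc2ccccc2OC)C1=O)C1=C(CCc2ccccc2)C(=O)C(OC)=C(C)C1=O | intermediate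
13 | disodium salt of 14 (both C2/C2' oxygens as sodium quinonolates) | COc1ccccc1CCC1=C(C2=C(CCc3ccccc3)C(=O)C([O-])=C(C)C2=O)C(=O)C(C)=C([O-])C1=O.[Na+].[Na+] | intermediate
14 | 2,2'-dihydroxy-6-[2-(2-methoxyphenyl)ethyl]-3,3'-dimethyl-6'-(2-phenylethyl)-5,5'-bi(1,4-benzoquinone) | COc1ccccc1CCC1=C(C2=C(CCc3ccccc3)C(=O)C(O)=C(C)C2=O)C(=O)C(C)=C(O)C1=O | target

## Step count and risks

Total step count: 8. Longest linear sequence: 8 steps (1 to 14); acids 9 and 11 are bought.

Three steps most likely to fail:

**Step 6.**
- Alkylation may run on to the second ring before much of the core is consumed.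
- Capture of the primary radical may be slow at a C–H flanked by the other quinone ring.
- The core may break down in hot acidic water, by addition of water at the free C6/C6' positions or by ring closure between the two quinone rings.

Fallback: the first chain is attached at the arene oxidation level by cross-coupling, setting out from 7 and coming back at 10. One equivalent of NBS in MeCN brominates the only free ring position of one ring of 7 and gives 6-bromo-2,2',4,4',5,5'-hexamethoxy-3,3'-dimethylbiphenyl F1, which is separated from unreacted 7 and from doubly brominated material on a robust, non-quinoid substrate. Hydroboration of styrene with 9-BBN gives 9-(2-phenylethyl)-9-borabicyclo[3.3.1]nonane F2. A B-alkyl Suzuki–Miyaura coupling of F1 with F2 (Pd(OAc)2, SPhos, K3PO4, THF/H2O, 65 °C) should give 2,2',4,4',5,5'-hexamethoxy-3,3'-dimethyl-6-(2-phenylethyl)biphenyl F3. Oxidative demethylation of F3 with (NH4)2Ce(NO3)6 in MeCN/H2O, as in step 5, gives 10.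

**Step 7.**
- One-electron oxidation of the electron-rich anisole ring of the acid (and of the chain once installed) by divalent silver or the sulfate radical anion may compete with decarboxylation and use up the acid.
- Addition to the more twisted and shielded ring A may be slow.

Fallback: the same radical is made thermally, without silver or persulfate, setting out from 10 and 11 and coming back at 12. Acid 11 is coupled with H2O2 by DCC in Et2O/CH2Cl2 at 0 °C to give bis[3-(2-methoxyphenyl)propanoyl] peroxide F4, which is kept in solution and not concentrated. Heating F4 with 10 in acetic acid at about 95 °C is the classical diacyl peroxide alkylation of quinones. O–O homolysis and loss of CO2 give the 2-(2-methoxyphenyl)ethyl radical, which adds to C6, and the adduct radical is oxidised by further peroxide to 12.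

**Step 8.**
- Hydroxide may attack ring positions other than C2/C2'.
- Base may induce tautomerisation through the quinone–CH2 positions.
- The second hydrolysis may stall once the first ring is anionic.

Fallback: the O–CH3 bond is broken instead of the ring C–O bond, under Lewis-acidic and base-free conditions, setting out from 12 and coming back at 14. BCl3 in CH2Cl2 (−78 to 0 °C) binds between each C1 carbonyl and the neighbouring C2 methoxy oxygen, and chloride removes the methyl group. This chelation-directed demethylation is known for methoxy groups next to a carbonyl and should spare the unchelated anisole ether. It gives the bis(dichloroboryl) ether of 14 F5, which aqueous work-up hydrolyses to 14.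

## Further compounds

F1 | step 6 | 6-bromo-2,2',4,4',5,5'-hexamethoxy-3,3'-dimethylbiphenyl | COc1c(Br)c(-c2cc(OC)c(OC)c(C)c2OC)c(OC)c(C)c1OC
F2 | step 6 | 9-(2-phenylethyl)-9-borabicyclo[3.3.1]nonane | c1ccccc1CCB1C2CCCC1CCC2
F3 | step 6 | 2,2',4,4',5,5'-hexamethoxy-3,3'-dimethyl-6-(2-phenylethyl)biphenyl | COc1c(CCc2ccccc2)c(-c2cc(OC)c(OC)c(C)c2OC)c(OC)c(C)c1OC
F4 | step 7 | bis[3-(2-methoxyphenyl)propanoyl] peroxide | COc1ccccc1CCC(=O)OOC(=O)CCc1ccccc1OC
F5 | step 8 | bis(dichloroboryl) ether of 14 | COc1ccccc1CCC1=C(C2=C(CCc3ccccc3)C(=O)C(OB(Cl)Cl)=C(C)C2=O)C(=O)C(C)=C(OB(Cl)Cl)C1=O
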